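## Structural features

The target consists of two chlorinated, oxygenated naphthalene-derived units: the upper unit (C1–C8a) holds the ketal carbon C1, the C2–C3 epoxide, the C4 ketone and the C5 phenol, and the lower unit (C1′–C8a′) holds the quaternary carbon C1′, the C2′–C3′ epoxide, the C4′ carbinol and the C5′ phenol. The units are joined three times: by the C8–C1′ bond, by the oxygen bridging C1 and C1′, and by the aryl ether oxygen between C1 and C8′. A five-membered ring (C1, C8a, C8, C1′, O) and a six-membered 1,3-dioxin ring (C1, O, C8′, C8a′, C1′, O) therefore share the C1–O–C1′ bridge of a 2,8-dioxabicyclo[3.2.1]octane. There are seven stereocentres, C1, C2 and C3 contiguous above and C1′, C2′, C3′ and C4′ below, of which the bridgeheads C1 and C1′ are locked relative to each other. Each epoxide oxygen lies on the ring face away from the other unit (anti to the C1–O–C8′ bond above, anti to the C1′–C8 bond below), and the C4′ hydroxyl is trans to the lower epoxide. Fragile groups are the two epoxides, the ketal, the doubly benzylic tertiary ether at C1′, the benzylic carbinol beside a free phenol, and the two aryl chlorides, which rule out hydrogenolysis. The real difficulty is the congested bridged ketal with two fully substituted carbons bonded to aryl carbons, the differentiation of two similar halves (ketone above, carbinol below), and the absolute configuration. The key step exploits the array C8a–C1(–O–)C1′–C8, in which two oxygen-bridged carbons attached to the ortho carbons C8a and C8 of the upper arene are the retron of a carbonyl ylide (C1–O–C1′) added across an aryne, while the C8′ oxygen on C1 marks the ester whose carbonyl supplies that ylide.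

## Logic of the disconnections

35 ⇒ 34 ⇒ 33. The O–Si bond at C4′ and the two O–CH2 acetal bonds at C5 and C5′ are cut. The reason is that both phenols and the carbinol must be masked through organolithium, ruthenium and oxidant steps. Nothing is gained in skeleton, but every earlier step becomes robust. The demand is a deprotection that spares two epoxides and the ketal, so acid is used only once, cold, and the silyl ether is removed last with buffered fluoride.

33 ⇒ 32. The two C–O bonds of the C2–C3 epoxide are cut, which leaves the C2=C3–C4 enone. Nucleophilic epoxidation of an enone is reliable and does not touch the rest. The demand is attack at C2 from the face anti to the C1–O–C8′ bond, which the lower arene under the upper ring should enforce.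

32 ⇒ 31. The C2=C3 bond is cut to two terminal alkenes, the vinyl group on C1 and an acryloyl group on C4a. This removes the upper carbocycle and reduces the upper unit to a benzene ring. The demand is a six-membered ring-closing metathesis between a hindered vinyl group and an electron-poor enone.

31 ⇒ 27 + 28. The C4a–C4 bond is cut to an aryl anion at C4a and an acyl donor. The bromine that steers the key step is thus reused as the handle for lithiation. A carbonylative palladium coupling is not used, because an acylpalladium at C4a would sit next to the C1 vinyl group and could add to it. The demand is that no ketone is present, which is why C4′ is reduced before this point.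

27 ⇒ 26 ⇒ 25 ⇒ 24. The C–O bonds of the lower epoxide, the O–Si bond and the C4′–H bond are cut in turn. The C4′ ketone is reduced while it is the only carbonyl in the molecule, which settles the ketone/carbinol difference between the two halves. The silyl ether and the upper arene then block one face so that the epoxide forms trans to the C4′ oxygen. Placing the epoxide before the organolithium step removes a 1,4-dihydronaphthalene that could aromatise by loss of the C1′ oxygen. The demand is facial control at C4′ by the remote C1′–C8 bond.

24 ⇒ 23. No bond is cut. The racemate is separated here because the dipole that forms 23 is achiral and the metal is expected to leave it before the cycloaddition. Resolving directly after the key step loses half the material at the earliest possible point.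

23 ⇒ 21 + 22 ⇒ 12 + 20. The C1′–C8 and C1–C8a bonds and the C1′–O bond are cut. This removes two rings and both bridgehead stereocentres at once and gives two flat, achiral fragments of similar size. The demand is that two transient species meet: the dipole must be formed before 22 is released, and 22 must react with defined regiochemistry, which the bromine at C4a provides.

12 ⇒ 10 ⇒ 9 ⇒ 6. The C1′=N2 unit is traced to a quinone carbonyl, not to an amine, because a free amine at C1′ would take the acyl group from the peri oxygen on C8′. The quinone comes from the naphthol and the naphthol from the tetralone by dehydrogenation. The demand is condensation at the C1′ carbonyl only, which the ester on the C8′ oxygen (activating) and the ether on the C5′ oxygen (deactivating the C4′ carbonyl) should secure.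

6 ⇒ 5 ⇒ 4 ⇒ 2 + 3 ⇒ 1. The acetal at the C5′ oxygen, the C6′–Cl bond, the ester C–O bond and the two methyl ethers are cut. The tetralone carbonyl chelates the C5′ hydroxyl, which lets the other phenol be acylated alone and then directs chlorination to C6′. A quinone or hydroquinone with two equivalent oxygens is avoided because it could not be differentiated.

20 ⇒ 19 ⇒ 15 ⇒ 14 ⇒ 13. The acetal, the C8a–O triflate and C8–Si bonds, and the two carbon–halogen bonds are cut. Iodine is placed at C8 and bromine at C4a because two bromines would exchange at the wrong position (the one between two oxygens). The silyl migration from oxygen to C8 also frees only the C8a oxygen, so the two resorcinol oxygens are differentiated without a protecting-group step.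

## Other disconnections considered

Alternative 1: The cut removes the C8′–O and bridging C1–O bonds and restores a C1–C8′ bond. It leads back to a symmetric perylenequinone-type dimer whose C1 and C1′ carry a peroxide bridge. In the forward step acid would ionise the O–O bond, C8′ would shift from C1 to oxygen, and the oxygen on C1′ would capture the C1 oxocarbenium, giving the bis-enone A1. In its favour: it is very short and needs no protecting groups, the symmetry of the peroxide means either aryl shift gives the same ketal, and both enones arrive together. Against it here: A1 has no chlorine, and it carries the C4 and C4′ carbonyls together, so the one reduction at C4′ must distinguish two nearly equivalent ketones. Its precursor is racemic, so the absolute configuration again needs a resolution. In comparison, this route is better than the chosen plan in step economy and equal to it on absolute configuration. It is weaker on halogen placement and on the ketone/carbinol differentiation, which the chosen plan settles by bringing the chlorines in with the fragments and having a single carbonyl at the time of reduction. Mechanistically both plans rest on a rearrangement or cycloaddition not yet shown on such substrates.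

Alternative 2: The cut is at C1′–C8a′ and C4′–C4a′. In the forward step a silyloxy diene that runs from the exocyclic carbon of an alkylidene phthalide (C1′) to C4′ would add to the unsubstituted double bond of a chlorobenzoquinone under a chiral oxazaborolidinium acid, and enolisation would give the spiro phthalide A2. In its favour: C1′ and C4′ would be set in relative and absolute terms in one catalytic step, which is better than the chosen plan on absolute configuration. The carbinol also arrives at the right oxidation level and protected, and the bond-forming reaction type is well established. Against it here: the step builds neither the ketal nor the upper ring. In A2, C1 is still a lactone carbonyl, C4a carries only hydrogen, and the two hydroquinone oxygens must be told apart. The orientation of the chloroquinone and the endo/exo sense have to be controlled, and enolisation must not be followed by loss of the silyloxy group with aromatisation. In comparison, the alternative is superior in enantiocontrol and precedent. The chosen plan delivers more of the skeleton in its key step (two rings, three bonds) and needs fewer steps afterwards.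

Alternative 3: The cut is at C1–C2 and at the C1–O bond to C8′. In the forward step iodine–lithium exchange on a Z-vinyl iodide chain at C4a would give a vinyllithium that attacks the lactone carbonyl of a spiro phthalide, closing the upper ring. Acid would then ionise the lactol so that the C8′ phenol closes the dioxin ring, giving A3. In its favour: every event has close precedent, the configuration at C1 follows from the bicyclic constraint, and the lower ring can be complete beforehand, so it is equal or better than the chosen plan in reliability and stereochemical security. Against it here: the spiro phthalide with C1′ already set must be made separately, the Z-vinyl iodide with its masked C4 ketone must be installed at a hindered position, acid is used with the lower epoxide in place, and the dioxolane must later be opened beside the new ketal. In comparison, the chosen plan is more convergent and shorter, because C1′–C8, C1′–O and C1–C8a come from one step and two simple fragments. Its key step is less certain.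

Key step: step 12

Remark on the chemistry: locants C1–C8a (upper unit) and C1′–C8a′ (lower unit) are those of the target throughout; 23 is a racemate and its SMILES shows the enantiomer that is carried on; 1, 3, 13 and 28 are taken as commercially available.

## Steps

Step 1
Reactants: 1 5,8-dimethoxy-3,4-dihydronaphthalen-1(2H)-one
Product: 2 5,8-dihydroxy-3,4-dihydronaphthalen-1(2H)-one
Conditions: BBr3 (2.5 equiv), CH2Cl2, −78 °C → rt; H2O
Reagents that add atoms: none
Why: Lewis-acid cleavage of both aryl methyl ethers (BBr3 demethylation) should give the hydroquinone ketone; the hydroxyl on C5′ becomes hydrogen-bonded to the C4′ ketone, which differentiates the two phenols.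

Step 2
Reactants: 2 5,8-dihydroxy-3,4-dihydronaphthalen-1(2H)-one; 3 acryloyl chloride
Product: 4 4-hydroxy-5-oxo-5,6,7,8-tetrahydronaphthalen-1-yl acrylate
Conditions: Et3N (1.1 equiv), CH2Cl2, −78 → −20 °C
Reagents that add atoms: none
Why: Chemoselective O-acylation should take the free C8′ hydroxyl, since the C5′ hydroxyl is chelated to the ketone and much less nucleophilic; the ester carbonyl carbon is the future C1.

Step 3
Reactants: 4 4-hydroxy-5-oxo-5,6,7,8-tetrahydronaphthalen-1-yl acrylate
Product: 5 3-chloro-4-hydroxy-5-oxo-5,6,7,8-tetrahydronaphthalen-1-yl acrylate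
Conditions: NCS (1.05 equiv), DMF, rt
Reagents that add atoms: N-chlorosuccinimide, O=C1CCC(=O)N1Cl
Why: Electrophilic aromatic chlorination directed by the free phenol to its only open ortho position C6′ (the para position carries the ester oxygen, and the acyloxy group is a much weaker director).

Step 4
Reactants: 5 3-chloro-4-hydroxy-5-oxo-5,6,7,8-tetrahydronaphthalen-1-yl acrylate
Product: 6 3-chloro-4-(methoxymethoxy)-5-oxo-5,6,7,8-tetrahydronaphthalen-1-yl acrylate
Conditions: MOMCl, iPr2NEt, CH2Cl2, 0 °C → rt
Reagents that add atoms: chloromethyl methyl ether, COCCl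
Why: O-alkylation of the chelated phenol to the methoxymethyl acetal, which tolerates fluoride, hydride and organolithium later and turns the C5′ oxygen into a donor that deactivates the C4′ carbonyl in step 7.

Step 5
Reactants: 6 3-chloro-4-(methoxymethoxy)-5-oxo-5,6,7,8-tetrahydronaphthalen-1-yl acrylate
Product: 9 3-chloro-5-hydroxy-4-(methoxymethoxy)naphthalen-1-yl acrylate, via silyl enol ether 7 (not isolated), via keto tautomer 8 (not isolated)
Conditions: TMSOTf, Et3N, CH2Cl2, 0 °C; then Pd(OAc)2 (10 mol %), O2 (1 atm), DMSO, 40 °C
Reagents that add atoms: none
Why: Saegusa–Ito dehydrogenation of the silyl enol ether gives the 2′,3′-enone 8, which is the keto tautomer of a naphthol and should aromatise at once; the base-free oxidation spares the aryl acrylate.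

Step 6
Reactants: 9 3-chloro-5-hydroxy-4-(methoxymethoxy)naphthalen-1-yl acrylate
Product: 10 3-chloro-4-(methoxymethoxy)-5,8-dioxo-5,8-dihydronaphthalen-1-yl acrylate
Conditions: PhI(OAc)2 (2.2 equiv), MeCN/H2O, 0 °C
Reagents that add atoms: water, O
Why: Hypervalent-iodine oxidation of a para-unsubstituted naphthol: water adds para to the activated phenol oxygen (C1′) and a second oxidation gives the 1,4-naphthoquinone, while the protected ring is not oxidised.

Step 7
Reactants: 10 3-chloro-4-(methoxymethoxy)-5,8-dioxo-5,8-dihydronaphthalen-1-yl acrylate
Product: 12 3-chloro-8-diazo-4-(methoxymethoxy)-5-oxo-5,8-dihydronaphthalen-1-yl acrylate, via tosylhydrazone 11 (not isolated)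
Conditions: TsNHNH2 (1.0 equiv), AcOH (cat.), THF, 0 °C; then aq. NaHCO3/CH2Cl2, dark
Reagents that add atoms: 4-methylbenzenesulfonohydrazide, Cc1ccc(cc1)S(=O)(=O)NN
Why: Condensation should occur at the C1′ carbonyl, which lies peri to the electron-poor acyloxy group, whereas the C4′ carbonyl is deactivated by the conjugated ether oxygen on C5′; the hydrazone tautomerises to the tosylazo naphthol and loses sulfinate with mild base (Bamford–Stevens-type elimination) to give the quinone diazide. No free amine is ever present beside the ester, so O-to-N acyl transfer cannot occur.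

Step 8
Reactants: 13 4-chlorobenzene-1,3-diol
Product: 14 4-chloro-6-iodobenzene-1,3-diol
Conditions: NIS (1.0 equiv), MeCN, 0 °C
Reagents that add atoms: N-iodosuccinimide, O=C1CCC(=O)N1I
Why: Electrophilic iodination at the most reactive position of the resorcinol, para to the C5 hydroxyl and ortho to the C8a hydroxyl, which is the future C8.

Step 9
Reactants: 14 4-chloro-6-iodobenzene-1,3-diol
Product: 15 2-bromo-4-chloro-6-iodobenzene-1,3-diol
Conditions: NBS (1.0 equiv), CH2Cl2/MeCN, −20 °C
Reagents that add atoms: N-bromosuccinimide, O=C1CCC(=O)N1Br
Why: Second electrophilic halogenation at the only remaining activated position, C4a between the two hydroxyls; iodine at C8 and bromine at C4a give two halogens of different exchange rate.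

Step 10
Reactants: 15 2-bromo-4-chloro-6-iodobenzene-1,3-diol
Product: 19 2-bromo-4-chloro-3-hydroxy-6-(trimethylsilyl)phenyl trifluoromethanesulfonate, via bis(trimethylsilyl) ether 16 (not isolated), via lithium phenoxide 17 (not isolated), via silyl ether triflate 18 (not isolated)
Conditions: HMDS, THF, 65 °C, evaporate; n-BuLi (1.0 equiv), THF, −100 °C; Tf2O, −100 → −78 °C; aq. NaHCO3, then dilute citric acid
Reagents that add atoms: hexamethyldisilazane, C[Si](C)(C)N[Si](C)(C)C; trifluoromethanesulfonic anhydride, O=S(=O)(OS(=O)(=O)C(F)(F)F)C(F)(F)F
Why: Iodine–lithium exchange is much faster than bromine–lithium exchange, so only C8 is lithiated; the aryllithium takes the silyl group from the neighbouring oxygen (retro-Brook 1,3-shift), which frees only the C8a oxygen for triflation. The silyl ether on the C5 oxygen falls off on work-up, so the two oxygens are differentiated without a separate step.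

Step 11
Reactants: 19 2-bromo-4-chloro-3-hydroxy-6-(trimethylsilyl)phenyl trifluoromethanesulfonate
Product: 20 2-bromo-4-chloro-3-(methoxymethoxy)-6-(trimethylsilyl)phenyl trifluoromethanesulfonate
Conditions: MOMCl, iPr2NEt, CH2Cl2, 0 °C → rt
Reagents that add atoms: chloromethyl methyl ether, COCCl
Why: O-alkylation of the hindered phenol with an amine base that does not trigger the silyl triflate; the acetal later stabilises the aryllithium at C4a and cannot undergo silyl migration.

Step 12
Reactants: 12 3-chloro-8-diazo-4-(methoxymethoxy)-5-oxo-5,8-dihydronaphthalen-1-yl acrylate; 20 2-bromo-4-chloro-3-(methoxymethoxy)-6-(trimethylsilyl)phenyl trifluoromethanesulfonate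
Product: 23 racemic bromo vinyl dienone cycloadduct, via carbonyl ylide 21 (not isolated), via aryne 22 (not isolated)
Conditions: Rh2(OAc)4 (2 mol %), 20 (1.5 equiv), 1,2-dichloroethane, 40 °C, slow addition of 12, dark; then CsF (3 equiv), MeCN, rt
Reagents that add atoms: none
Why: Proposed new method: Rh2(OAc)4 (divalent rhodium) should strip dinitrogen from 12 to a quinoid rhodium carbenoid at C1′, the peri acrylate carbonyl oxygen should add to it (six-membered closure of the dioxin ring, C1′–O), and loss of the metal should leave ylide 21, an aromatic naphthoxide para to a vinyl dioxinylium. Fluoride should then free aryne 22 from 20; the carbanionic terminus C1′ adds to C8 and the aryl anion at C8a collapses on cationic C1, which closes the five-membered ring as a [3+2] cycloaddition (concerted or stepwise) and leaves the lower ring as the C2′=C3′–C4′ enone. The closest known reaction types are rhodium-catalysed carbonyl ylide formation from diazo carbonyl compounds with a neighbouring ester or ketone followed by [3+2] capture by alkynes or alkenes, and the [3+2] additions of arynes to other 1,3-dipoles; the combination of a quinone diazide, an ester-derived ylide and an aryne has not been shown. C1 and C1′ are created together and their relative configuration is fixed by geometry, since the aryne adds to one face of the planar dipole and the bridged ketal can exist in one relative form only. The dipole is achiral and the catalyst is expected to leave it, so 23 should be racemic and the absolute configuration is secured in step 13. Regiocontrol on the aryne comes from the inductively withdrawing bromine beside C8a, which places the developing aryl anion next to it and sends C1′ to the remote carbon C8. Attack through C1′ in preference to the naphthoxide oxygen or C3′ is favoured because only that mode lets the aryl anion close on C1 through a five-membered ring. Forming the dipole before the aryne is released keeps free diazo compound away from the aryne, which would otherwise add to it as a 1,3-dipole.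

Step 13
Reactants: 23 racemic bromo vinyl dienone cycloadduct
Product: 24 bromo vinyl dienone cycloadduct as single enantiomer
Conditions: preparative HPLC, amylose tris(3,5-dimethylphenylcarbamate) stationary phase, hexane/i-PrOH
Reagents that add atoms: none
Why: Chromatographic resolution on a polysaccharide carbamate phase, chosen because the rigid aromatic ketone is the kind of racemate such phases separate and because half the material is then lost as early as possible; the mirror-image form is set aside. The C1 and C1′ geometries of 24 are those of 35, and every later stereocentre is set relative to them.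

Step 14
Reactants: 24 bromo vinyl dienone cycloadduct as single enantiomer
Product: 25 C4′ allylic alcohol
Conditions: NaBH4, CeCl3·7H2O, MeOH/THF, −78 °C
Reagents that add atoms: none
Why: Luche 1,2-reduction of the only ketone in the molecule; hydride should add to the C4′ face opposite the upper arene, whose C7–H edge lies under the lower ring because the C1′–C8 bond is pseudo-axial, so the hydroxyl ends up cis to the C1′–C8 bond as in the target.

Step 15
Reactants: 25 C4′ allylic alcohol
Product: 26 C4′ tert-butyldimethylsilyl ether
Conditions: TBSCl, imidazole, DMAP (cat.), DMF, rt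
Reagents that add atoms: tert-butyldimethylsilyl chloride, CC(C)(C)[Si](C)(C)Cl
Why: Silylation under basic conditions, chosen over a silyl triflate because the allylic, doubly benzylic C1′–O bond could ionise under Lewis acid; the bulky group also shields its face of the ring for step 16.

Step 16
Reactants: 26 C4′ tert-butyldimethylsilyl ether
Product: 27 lower epoxide
Conditions: DMDO (1.3 equiv), acetone/CH2Cl2, 0 °C
Reagents that add atoms: dimethyldioxirane, CC1(C)OO1
Why: Neutral electrophilic epoxidation of the cis-disubstituted ring alkene, which should react faster than the monosubstituted vinyl group on the ketal carbon; the oxidant approaches the face opposite both the silyloxy group and the upper arene, so the epoxide forms trans to the C4′ oxygen and anti to the C1′–C8 bond. With the alkene gone, the lower ring can no longer aromatise in the basic and metal-catalysed steps that follow.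

Step 17
Reactants: 27 lower epoxide; 28 N-methoxy-N-methylacrylamide
Product: 31 C4a acryloyl compound, via aryllithium 29 (not isolated), via lithium hemiaminal alkoxide 30 (not isolated)
Conditions: t-BuLi (2.0 equiv), THF, −78 °C, 5 min; 28 (1.5 equiv), −78 °C; cold aq. NH4Cl
Reagents that add atoms: none
Why: Bromine–lithium exchange at C4a (faster than any deprotonation or attack on the epoxide at this temperature; the ortho acetal oxygen stabilises the aryllithium) and Weinreb ketone synthesis; the chelated tetrahedral adduct holds until the quench, so no second addition occurs and the aryl vinyl ketone is released only on work-up.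

Step 18
Reactants: 31 C4a acryloyl compound
Product: 32 upper enone
Conditions: second-generation Grubbs catalyst (5 mol %), CH2Cl2, 40 °C
Reagents that add atoms: none
Why: Ring-closing metathesis between the acryloyl and the C1 vinyl groups forms C2=C3 in a six-membered ring with loss of ethene; both alkenes are held close on adjacent arene carbons, and no other terminal alkene is present.

Step 19
Reactants: 32 upper enone
Product: 33 bis-epoxide
Conditions: t-BuOOH, DBU, CH2Cl2, 0 °C
Reagents that add atoms: tert-butyl hydroperoxide, CC(C)(C)OO
Why: Nucleophilic (Weitz–Scheffer) epoxidation of the enone; the peroxide anion adds to C2 from the face anti to the C1–O–C8′ bond, because the lower arene lies under the other face, and the enolate closes to the epoxide on that same face as in the target.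

Step 20
Reactants: 33 bis-epoxide
Product: 34 bis-phenol silyl ether
Conditions: TFA/CH2Cl2 (1:10), H2O (5 equiv), 0 °C; aq. NaHCO3
Reagents that add atoms: none
Why: Acid hydrolysis of the two aryl methoxymethyl acetals; the epoxides should survive because each epoxide carbon is flanked by an electron-withdrawing centre, trifluoroacetate is a poor nucleophile and the temperature is low. The silyl ether is kept so that the benzylic C4′ oxygen stays masked during the acid treatment.

Step 21
Reactants: 34 bis-phenol silyl ether
Product: 35 CNP0289684.3
Conditions: HF·pyridine, pyridine, THF, 0 °C → rt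
Reagents that add atoms: none
Why: Fluoride cleavage of the secondary silyl ether under buffered conditions that leave epoxides, ketal and phenols alone; no stereocentre is touched.

## Compound list

1 | 5,8-dimethoxy-3,4-dihydronaphthalen-1(2H)-one | COc1ccc(OC)c2c1CCCC2=O | starting material
2 | 5,8-dihydroxy-3,4-dihydronaphthalen-1(2H)-one | Oc1ccc(O)c2c1CCCC2=O | intermediate
3 | acryloyl chloride | C=CC(=O)Cl | starting material
4 | 4-hydroxy-5-oxo-5,6,7,8-tetrahydronaphthalen-1-yl acrylate | C=CC(=O)Oc1ccc(O)c2c1CCCC2=O | intermediate
5 | 3-chloro-4-hydroxy-5-oxo-5,6,7,8-tetrahydronaphthalen-1-yl acrylate | C=CC(=O)Oc1cc(Cl)c(O)c2c1CCCC2=O | intermediate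
6 | 3-chloro-4-(methoxymethoxy)-5-oxo-5,6,7,8-tetrahydronaphthalen-1-yl acrylate | C=CC(=O)Oc1cc(Cl)c(OCOC)c2c1CCCC2=O | intermediate
7 | 3-chloro-4-(methoxymethoxy)-5-(trimethylsilyloxy)-7,8-dihydronaphthalen-1-yl acrylate | C=CC(=O)Oc1cc(Cl)c(OCOC)c2c1CCC=C2O[Si](C)(C)C | intermediate
8 | 3-chloro-4-(methoxymethoxy)-5-oxo-5,8-dihydronaphthalen-1-yl acrylate | C=CC(=O)Oc1cc(Cl)c(OCOC)c2c1CC=CC2=O | intermediate
9 | 3-chloro-5-hydroxy-4-(methoxymethoxy)naphthalen-1-yl acrylate | C=CC(=O)Oc1cc(Cl)c(OCOC)c2c(O)cccc12 | intermediate
10 | 3-chloro-4-(methoxymethoxy)-5,8-dioxo-5,8-dihydronaphthalen-1-yl acrylate | C=CC(=O)Oc1cc(Cl)c(OCOC)c2c1C(=O)C=CC2=O | intermediate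
11 | 3-chloro-4-(methoxymethoxy)-5-oxo-8-(tosylhydrazinylidene)-5,8-dihydronaphthalen-1-yl acrylate | C=CC(=O)Oc1cc(Cl)c(OCOC)c2c1C(=NNS(=O)(=O)c1ccc(C)cc1)C=CC2=O | intermediate
12 | 3-chloro-8-diazo-4-(methoxymethoxy)-5-oxo-5,8-dihydronaphthalen-1-yl acrylate (quinone diazide, diazo carbon C1′ peri to the acrylate) | C=CC(=O)Oc1cc(Cl)c(OCOC)c2c1C(=[N+]=[N-])C=CC2=O | intermediate
13 | 4-chlorobenzene-1,3-diol (4-chlororesorcinol) | Oc1ccc(Cl)c(O)c1 | starting material
14 | 4-chloro-6-iodobenzene-1,3-diol | Oc1cc(O)c(Cl)cc1I | intermediate
15 | 2-bromo-4-chloro-6-iodobenzene-1,3-diol | Oc1c(Br)c(O)c(Cl)cc1I | intermediate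
16 | 2-bromo-4-chloro-6-iodo-1,3-bis(trimethylsilyloxy)benzene | C[Si](C)(C)Oc1c(Br)c(O[Si](C)(C)C)c(Cl)cc1I | intermediate
17 | lithium 2-bromo-4-chloro-6-(trimethylsilyl)-3-(trimethylsilyloxy)phenolate | [Li+].[O-]c1c(Br)c(O[Si](C)(C)C)c(Cl)cc1[Si](C)(C)C | intermediate
18 | 2-bromo-4-chloro-6-(trimethylsilyl)-3-(trimethylsilyloxy)phenyl trifluoromethanesulfonate | C[Si](C)(C)Oc1c(Cl)cc([Si](C)(C)C)c(OS(=O)(=O)C(F)(F)F)c1Br | intermediate
19 | 2-bromo-4-chloro-3-hydroxy-6-(trimethylsilyl)phenyl trifluoromethanesulfonate | Oc1c(Cl)cc([Si](C)(C)C)c(OS(=O)(=O)C(F)(F)F)c1Br | intermediate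
20 | 2-bromo-4-chloro-3-(methoxymethoxy)-6-(trimethylsilyl)phenyl trifluoromethanesulfonate | COCOc1c(Cl)cc([Si](C)(C)C)c(OS(=O)(=O)C(F)(F)F)c1Br | intermediate
21 | carbonyl ylide: naphthoxide (oxide on C4′) bridged through the C1′ and C8′ oxygens by a cationic, vinyl-bearing C1 (2-vinyl-1,3-dioxin-2-ylium), C5′ methoxymethyl ether, C6′ chloride | [O-]c1ccc2O[C+](C=C)Oc3cc(Cl)c(OCOC)c1c32 | intermediate
22 | 3-bromo-5-chloro-4-(methoxymethoxy)-1,2-didehydrobenzene (aryne, triple bond C8–C8a) | COCOC1=C(Br)C#CC=C1Cl | intermediate
23 | racemic cycloadduct: 2,8-dioxabicyclo[3.2.1]octane ketal with vinyl on C1, bromine on C4a, methoxymethyl ethers on the C5 and C5′ oxygens, chlorine on C6 and C6′, lower C2′=C3′–C4′ enone | Brc1c(OCOC)c(Cl)cc2c1[C@@]1(Oc3cc(Cl)c(OCOC)c4c3[C@]2(O1)C=CC4=O)C=C | intermediate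
24 | the cycloadduct of 23 as single enantiomer, C1 and C1′ configured as in 35 | Brc1c(OCOC)c(Cl)cc2c1[C@@]1(Oc3cc(Cl)c(OCOC)c4c3[C@]2(O1)C=CC4=O)C=C | intermediate
25 | C4′ allylic alcohol of 24, hydroxyl cis to the C1′–C8 bond and trans to the C1′–O bridge | Brc1c(OCOC)c(Cl)cc2c1[C@@]1(Oc3cc(Cl)c(OCOC)c4c3[C@]2(O1)C=C[C@H]4O)C=C | intermediate
26 | tert-butyldimethylsilyl ether of 25 | Brc1c(OCOC)c(Cl)cc2c1[C@@]1(Oc3cc(Cl)c(OCOC)c4c3[C@]2(O1)C=C[C@H]4O[Si](C)(C)C(C)(C)C)C=C | intermediate
27 | 2′,3′-epoxide of 26, epoxide oxygen trans to the C4′ silyloxy group and anti to the C1′–C8 bond | Brc1c(OCOC)c(Cl)cc2c1[C@@]1(Oc3cc(Cl)c(OCOC)c4c3[C@]2(O1)[C@@H]1O[C@@H]1[C@H]4O[Si](C)(C)C(C)(C)C)C=C | intermediate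
28 | N-methoxy-N-methylacrylamide | C=CC(=O)N(C)OC | starting material
29 | C4a aryllithium derived from 27 | [Li]c1c(OCOC)c(Cl)cc2c1[C@@]1(Oc3cc(Cl)c(OCOC)c4c3[C@]2(O1)[C@@H]1O[C@@H]1[C@H]4O[Si](C)(C)C(C)(C)C)C=C | intermediate
30 | lithium alkoxide of the tetrahedral adduct of 29 and 28 | [Li+].[O-]C(C=C)(N(C)OC)c1c(OCOC)c(Cl)cc2c1[C@@]1(Oc3cc(Cl)c(OCOC)c4c3[C@]2(O1)[C@@H]1O[C@@H]1[C@H]4O[Si](C)(C)C(C)(C)C)C=C | intermediate
31 | aryl vinyl ketone: acryloyl group on C4a in place of the bromine of 27 | C=CC(=O)c1c(OCOC)c(Cl)cc2c1[C@@]1(Oc3cc(Cl)c(OCOC)c4c3[C@]2(O1)[C@@H]1O[C@@H]1[C@H]4O[Si](C)(C)C(C)(C)C)C=C | intermediate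
32 | upper ring closed: C2=C3–C4 enone, lower epoxide and silyl ether, both phenols as methoxymethyl ethers | O=C1c2c(OCOC)c(Cl)cc3c2[C@@]2(Oc4cc(Cl)c(OCOC)c5c4[C@]3(O2)[C@@H]2O[C@@H]2[C@H]5O[Si](C)(C)C(C)(C)C)C=C1 | intermediate
33 | 2,3-epoxide of 32, epoxide oxygen anti to the C1–O–C8′ bond and syn to the C1–O–C1′ bridge | O=C1c2c(OCOC)c(Cl)cc3c2[C@@]2(Oc4cc(Cl)c(OCOC)c5c4[C@]3(O2)[C@@H]2O[C@@H]2[C@H]5O[Si](C)(C)C(C)(C)C)[C@@H]2O[C@H]12 | intermediate
34 | bis-phenol of 33 with the C4′ silyl ether retained | O=C1c2c(O)c(Cl)cc3c2[C@@]2(Oc4cc(Cl)c(O)c5c4[C@]3(O2)[C@@H]2O[C@@H]2[C@H]5O[Si](C)(C)C(C)(C)C)[C@@H]2O[C@H]12 | intermediate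
35 | CNP0289684.3 | O=C1c2c(O)c(Cl)cc3c2[C@@]2(Oc4cc(Cl)c(O)c5c4[C@]3(O2)[C@@H]2O[C@@H]2[C@H]5O)[C@@H]2O[C@H]12 | target

## Step count and least certain steps

Total: 21 steps (20 reactions and one resolution). Longest linear sequence: 17 steps (steps 1–7 and 12–21); the aryne branch (steps 8–11) joins at step 12.

Step 12 (key step). The most likely failure is loss of the dipole before it meets the aryne, by oligomerisation through naphthoxide attack on the dioxinylium carbon or by O-arylation of the naphthoxide. The carbenoid may also form too slowly from a quinone diazide, so that remaining diazo compound adds to the aryne. The fallback uses known chemistry only (aryl Grignard addition to a quinone carbonyl, lactonisation, vinyl Grignard addition to a lactone, phenol ketalisation); it sets out from quinone 10 and returns at 26. Commercial 4-chloro-3-hydroxybenzoic acid F1 is iodinated para to the hydroxyl (NIS) to 4-chloro-5-hydroxy-2-iodobenzoic acid F2, which is brominated at the remaining ortho position (NBS) to 2-bromo-4-chloro-3-hydroxy-6-iodobenzoic acid F3 and then alkylated twice (MOMCl, iPr2NEt) to the methoxymethyl ester ether F4. Iodine–magnesium exchange (iPrMgCl·LiCl, THF, −40 °C) gives the arylmagnesium chloride F5, which should add to the more electrophilic C1′ carbonyl of 10; the alkoxide closes on the ester to the racemic spiro phthalide F6, with C1′–C8 and C1′–O in place and C1 as lactone carbonyl. Luche reduction as in step 14 gives the alcohol F7, and silylation as in step 15 gives the silyl ether F8. Excess CH2=CHMgBr adds to the lactone and removes the acrylate, giving the lactol F9; PPTS closes it with the C8′ phenol to the bridged ketal F10, the racemate of 26. The chiral-phase separation of step 13 applied to F10 returns 26.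

Step 7. Condensation may occur at the wrong carbonyl, or the hydrazide or the liberated sulfinate may add to the acrylate. The fallback replaces electronic control by chelation control; it sets out from 10 and returns at 12. MgBr2·OEt2 removes the methoxymethyl group peri to the quinone carbonyl and gives the hydroxyquinone F11, in which the C4′ carbonyl is tied up in a hydrogen bond. Condensation is then left to the C1′ carbonyl and gives the tosylhydrazone F12, and base releases the hydroxy quinone diazide F13. MOMCl and iPr2NEt reinstall the acetal to give 12.

Step 17. Acylation of the doubly ortho-substituted aryllithium by the amide may be slow, conjugate addition may compete, or the liberated amine may add to the vinyl ketone. The fallback sets out from 27 and returns at 32. The same aryllithium 29 is trapped with acrolein, which is small and reacts only by 1,2-addition, to give the allylic alcohol F14 as a mixture at the new carbinol. Ring-closing metathesis with the second-generation Grubbs catalyst, now starting at an unhindered allylic alcohol, gives the cyclohexenol F15, and Dess–Martin periodinane oxidises it to the enone 32.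

Step 20. Acid may open the lower epoxide or ionise the C1′–O or C4′–O bond before both acetals are gone. The fallback avoids protic acid and merges the last two steps; it sets out from 33 and returns at 35. TMSOTf with 2,2′-bipyridyl transfers silicon to the aryl acetal oxygens and gives the bis(trimethylsilyl) ether F16. HF·pyridine then removes the three silyl groups in one operation and gives 35, without passing through 34.

## Further compounds

F1 | step 12 | 4-chloro-3-hydroxybenzoic acid | OC(=O)c1ccc(Cl)c(O)c1
F2 | step 12 | 4-chloro-5-hydroxy-2-iodobenzoic acid | OC(=O)c1cc(O)c(Cl)cc1I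
F3 | step 12 | 2-bromo-4-chloro-3-hydroxy-6-iodobenzoic acid | OC(=O)c1c(Br)c(O)c(Cl)cc1I
F4 | step 12 | methoxymethyl 2-bromo-4-chloro-6-iodo-3-(methoxymethoxy)benzoate | COCOC(=O)c1c(Br)c(OCOC)c(Cl)cc1I
F5 | step 12 | arylmagnesium chloride from F4 (magnesium in place of iodine) | COCOC(=O)c1c(Br)c(OCOC)c(Cl)cc1[Mg]Cl
F6 | step 12 | racemic spiro phthalide: lactone C1(=O)–O–C1′, lower dienone, acrylate on the C8′ oxygen, bromine on C4a | O=C1O[C@@]2(C=CC(=O)c3c(OCOC)c(Cl)cc(OC(=O)C=C)c32)c2cc(Cl)c(OCOC)c(Br)c12
F7 | step 12 | C4′ alcohol of F6, hydroxyl cis to the C1′–C8 bond | O=C1O[C@@]2(C=C[C@@H](O)c3c(OCOC)c(Cl)cc(OC(=O)C=C)c32)c2cc(Cl)c(OCOC)c(Br)c12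
F8 | step 12 | tert-butyldimethylsilyl ether of F7 | O=C1O[C@@]2(C=C[C@@H](O[Si](C)(C)C(C)(C)C)c3c(OCOC)c(Cl)cc(OC(=O)C=C)c32)c2cc(Cl)c(OCOC)c(Br)c12
F9 | step 12 | lactol: vinyl and hydroxyl on C1, free C8′ phenol | OC1(C=C)O[C@@]2(C=C[C@@H](O[Si](C)(C)C(C)(C)C)c3c(OCOC)c(Cl)cc(O)c32)c2cc(Cl)c(OCOC)c(Br)c12
F10 | step 12 | racemate of 26 | Brc1c(OCOC)c(Cl)cc2c1[C@@]1(Oc3cc(Cl)c(OCOC)c4c3[C@]2(O1)C=C[C@H]4O[Si](C)(C)C(C)(C)C)C=C
F11 | step 7 | 3-chloro-4-hydroxy-5,8-dioxo-5,8-dihydronaphthalen-1-yl acrylate | C=CC(=O)Oc1cc(Cl)c(O)c2c1C(=O)C=CC2=O
F12 | step 7 | 3-chloro-4-hydroxy-5-oxo-8-(tosylhydrazinylidene)-5,8-dihydronaphthalen-1-yl acrylate | C=CC(=O)Oc1cc(Cl)c(O)c2c1C(=NNS(=O)(=O)c1ccc(C)cc1)C=CC2=O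
F13 | step 7 | 3-chloro-8-diazo-4-hydroxy-5-oxo-5,8-dihydronaphthalen-1-yl acrylate | C=CC(=O)Oc1cc(Cl)c(O)c2c1C(=[N+]=[N-])C=CC2=O
F14 | step 17 | C4a 1-hydroxyprop-2-enyl compound (allylic alcohol, both carbinol epimers) | C=CC(O)c1c(OCOC)c(Cl)cc2c1[C@@]1(Oc3cc(Cl)c(OCOC)c4c3[C@]2(O1)[C@@H]1O[C@@H]1[C@H]4O[Si](C)(C)C(C)(C)C)C=C
F15 | step 17 | C4 alcohol corresponding to enone 32 (both carbinol epimers) | OC1c2c(OCOC)c(Cl)cc3c2[C@@]2(Oc4cc(Cl)c(OCOC)c5c4[C@]3(O2)[C@@H]2O[C@@H]2[C@H]5O[Si](C)(C)C(C)(C)C)C=C1
F16 | step 20 | bis(trimethylsilyl) aryl ether of 34 | O=C1c2c(O[Si](C)(C)C)c(Cl)cc3c2[C@@]2(Oc4cc(Cl)c(O[Si](C)(C)C)c5c4[C@]3(O2)[C@@H]2O[C@@H]2[C@H]5O[Si](C)(C)C(C)(C)C)[C@@H]2O[C@H]12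
A1 | alternative 1 | dechloro bridged bis-enone diketone with both phenols free | O=C1c2c(O)ccc3c2[C@@]2(Oc4ccc(O)c5c4[C@]3(O2)C=CC5=O)C=C1
A2 | alternative 2 | spiro phthalide with lower cyclohexene silyl ether and chlorohydroquinone arene | O=C1O[C@@]2(C=C[C@@H](O[Si](C)(C)C(C)(C)C)c3c(O)c(Cl)cc(O)c32)c2cc(Cl)c(OCOC)cc12
A3 | alternative 3 | bridged ketal with upper cyclohexene (C4 as dioxolane) and complete lower ring | C12(OCCO1)c3c(OCOC)c(Cl)cc4c3[C@@]3(Oc5cc(Cl)c(OCOC)c6c5[C@]4(O3)[C@@H]3O[C@@H]3[C@H]6O[Si](C)(C)C(C)(C)C)C=C2
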